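**Retrosynthetic overview**
- Last, fluoride frees the C4 hydroxyl, which closes the 1,4-oxygen bridge (hemiketal) across the ten-membered ring. The ylidene butenolide comes from a ring-fused furan by [4+2] addition of singlet oxygen and dehydration.
- Key step: the C7–C11 bond and the furan (C6, C7, C11, C12, O) arise from a propargyl vinyl ether by a [3,3]-sigmatropic propargyl Claisen shift and cycloisomerisation inside a cyclodecyne.
- The ten-membered carbocycle is closed before that, at C5–C6, by adding an alkynylchromium to an aldehyde.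
- The open chain comes from a C1–C2 union. A C2–C5 organolithium (C4 bought in a terpene tertiary alcohol) adds to a C1/C6–C10 butyrolactone (C8 bought in an amino-acid-derived lactone, C10 set by trans alkylation).
- Ring order: carbocycle, furan, butenolide, oxygen bridge. The C8 ester goes on after the furan is made.

Assumption: every compound marked starting material below is a catalogue item, and germacrane numbering is used in the names (C1 hemiketal carbon, C4 methyl carbinol carbon, C5=C6, C7=C11, C8 acyloxy carbon, C10 methyl-bearing CH, C12 lactone C=O, C13 acetoxymethyl carbon).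

**Step 1**
Reactants: 1 (S)-5-(hydroxymethyl)dihydrofuran-2(3H)-one
Product: 3 (S)-5-ethynyldihydrofuran-2(3H)-one, via lactone aldehyde 2 (not isolated)
Conditions: Dess–Martin periodinane, CH2Cl2, 0 °C to rt; filter, concentrate; then dimethyl (1-diazo-2-oxopropyl)phosphonate, K2CO3, MeOH, 0 °C to rt; pH 4 work-up
Reagents that add atoms: dimethyl (1-diazo-2-oxopropyl)phosphonate, COP(=O)(OC)C(=[N+]=[N-])C(C)=O
Why: Dess–Martin oxidation followed by Ohira–Bestmann (Seyferth–Gilbert) homologation turns CH2OH into the C7≡C6 alkyne under mild carbonate conditions, any opened lactone recloses on acidification, and the bought C8 centre (S) is kept.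

**Step 2**
Reactants: 3 (S)-5-ethynyldihydrofuran-2(3H)-one
Product: 4 (3R,5S)-3-methyl-5-[(trimethylsilyl)ethynyl]dihydrofuran-2(3H)-one
Conditions: LiN(iPr)2 (2.2 equiv), THF, −78 °C; MeI (1.05 equiv), −78 °C; then Me3SiCl, −78 to 0 °C
Reagents that add atoms: iodomethane, [CH3]I; chlorotrimethylsilane, C[Si](C)(C)Cl
Why: In this lactone enolate alkylation the enolate of the acetylide/enolate dianion takes methyl on the face anti to the C8 alkynyl group, which sets C10 (R, trans lactone, minor cis isomer removed by chromatography), and Me3SiCl then caps the acetylide.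

**Step 3**
Reactants: 5 (S)-(+)-linalool
Product: 6 (5S)-5-ethenyl-5-methyltetrahydrofuran-2-ol (anomer mixture)
Conditions: O3 (1.0 equiv), CH2Cl2, −78 °C; Me2S, −78 °C to rt
Reagents that add atoms: ozone, [O-][O+]=O
Why: Chemoselective ozonolysis works because the trisubstituted alkene reacts far faster than the vinyl group, and the hydroxy aldehyde closes to the lactol with the bought C4 centre untouched.

**Step 4**
Reactants: 6 (5S)-5-ethenyl-5-methyltetrahydrofuran-2-ol
Product: 7 (3S)-5-iodo-3-methylpent-1-en-3-yl formate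
Conditions: PhI(OAc)2 (1.1 equiv), I2 (1.0 equiv), cyclohexane–CH2Cl2, tungsten lamp, 20 °C
Reagents that add atoms: iodine, [I][I]
Why: In this Suárez alkoxyl-radical β-fragmentation the lactol hypoiodite homolyses, the anomeric alkoxyl radical cleaves off the surplus lactol carbon as the C4 formate, and iodine traps the primary C2 radical (ring closure onto the vinyl group would be 4-exo or 5-endo and is slow).

**Step 5**
Reactants: 7 (3S)-5-iodo-3-methylpent-1-en-3-yl formate; 4 (3R,5S)-3-methyl-5-[(trimethylsilyl)ethynyl]dihydrofuran-2(3H)-one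
Product: 10 (3S,7R,9S)-3,9-dihydroxy-3,7-dimethyl-11-(trimethylsilyl)undec-1-en-10-yn-6-one, via lithium iodoalkoxide 8 (not isolated), via dilithio reagent 9 (not isolated)
Conditions: 7, MeLi (2.05 equiv), Et2O, −78 °C; t-BuLi (2.1 equiv), −78 °C; then 4, THF, −78 °C; pH 7 buffer; crude product used at once
Reagents that add atoms: none
Why: MeLi removes the formate before iodine–lithium exchange so the new C2–Li cannot attack it, and single 1,2-addition of the alkyllithium to the γ-lactone (the lithium lactolate is stable at −78 °C) makes the C1–C2 bond and the C1 ketone without touching C4, C8 or C10.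

**Step 6**
Reactants: 10 (3S,7R,9S)-3,9-dihydroxy-3,7-dimethyl-11-(trimethylsilyl)undec-1-en-10-yn-6-one
Product: 11 (3S,7R,9S)-3,7-dimethyl-3,9-bis(triethylsilyloxy)-11-(trimethylsilyl)undec-1-en-10-yn-6-one
Conditions: Et3SiOTf (2.5 equiv), 2,6-lutidine, CH2Cl2, −78 to −20 °C
Reagents that add atoms: triethylsilyl trifluoromethanesulfonate, CC[Si](CC)(CC)OS(=O)(=O)C(F)(F)F
Why: Silyl ether formation at both hydroxyls stops spiroketalisation at C1, leaves the later C5 hydroxyl as the only free one, and avoids a propargylic ester in the gold step.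

**Step 7**
Reactants: 11 (3S,7R,9S)-3,7-dimethyl-3,9-bis(triethylsilyloxy)-11-(trimethylsilyl)undec-1-en-10-yn-6-one
Product: 12 (2S,6R,8S)-2,6-dimethyl-5-oxo-2,8-bis(triethylsilyloxy)-10-(trimethylsilyl)dec-9-ynal
Conditions: O3, CH2Cl2, −78 °C; Me2S, −78 °C to rt
Reagents that add atoms: ozone, [O-][O+]=O
Why: Ozonolysis cleaves the only alkene to the non-enolisable C5 aldehyde, and the silylalkyne is inert to one equivalent of ozone at −78 °C.

**Step 8**
Reactants: 12 (2S,6R,8S)-2,6-dimethyl-5-oxo-2,8-bis(triethylsilyloxy)-10-(trimethylsilyl)dec-9-ynal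
Product: 13 (2S,6R,8S)-10-iodo-2,6-dimethyl-5-oxo-2,8-bis(triethylsilyloxy)dec-9-ynal
Conditions: N-iodosuccinimide, AgNO3 (10 mol %), acetone, rt, dark
Reagents that add atoms: N-iodosuccinimide, O=C1CCC(=O)N1I
Why: Silver-catalysed iododesilylation exchanges only the alkynyl silicon for iodine and leaves the silyl ethers, the ketone and the aldehyde alone.

**Step 9**
Reactants: 13 (2S,6R,8S)-10-iodo-2,6-dimethyl-5-oxo-2,8-bis(triethylsilyloxy)dec-9-ynal
Product: 14 (2R,4S,8S)-7-hydroxy-2,8-dimethyl-4,8-bis(triethylsilyloxy)cyclodec-5-yn-1-one (ring locants; both carbinol epimers at germacrane C5)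
Conditions: CrCl2 (8 equiv), NiCl2 (2 mol %), THF–DMF, syringe-pump addition to 2 mM, rt
Reagents that add atoms: none
Why: In this intramolecular Nozaki–Hiyama–Kishi reaction the alkynylchromium adds to the aldehyde and not to the ketone, closing the C5–C6 bond as in known ten-membered cycloalkynol closures, and the new C5 carbinol centre needs no control because step 11 destroys it.

**Step 10**
Reactants: 14 (2R,4S,8S)-7-hydroxy-2,8-dimethyl-4,8-bis(triethylsilyloxy)cyclodec-5-yn-1-one; 15 propynal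
Product: 16 (E)-3-oxoprop-1-enyl ether of 14 at the C5 oxygen (propargyl vinyl ether)
Conditions: 15 (1.5 equiv), DABCO (10 mol %), CH2Cl2, 0 °C
Reagents that add atoms: none
Why: Amine-catalysed oxa-Michael addition of the only free hydroxyl to the ynal gives the (E)-β-alkoxyacrolein that carries C11, C12 and C13.

**Step 11**
Reactants: 16 (E)-3-oxoprop-1-enyl ether of 14
Product: 18 (4S,6R,10S)-6,10-dimethyl-7-oxo-4,10-bis(triethylsilyloxy)-4,5,6,7,8,9,10,11-octahydrocyclodeca[b]furan-3-carbaldehyde, via allenyl malonaldehyde 17 (not isolated)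
Conditions: Ph3PAuCl (5 mol %), AgBF4 (5 mol %), CH2Cl2, rt
Why-relevant reagents that add atoms follow on the next line.
Reagents that add atoms: none
Why: The propargyl Claisen [3,3]-sigmatropic rearrangement, accelerated by monovalent gold and by release of cycloalkyne strain, forms the C7–C11 bond and a C5=C6=C7 allene; either enol oxygen of the symmetric malonaldehyde then adds to C6 (Kirsch furan synthesis), which gives the furan, turns C5 into CH2 and leaves C13 as CHO.

**Step 12**
Reactants: 18 (4S,6R,10S)-6,10-dimethyl-7-oxo-4,10-bis(triethylsilyloxy)-4,5,6,7,8,9,10,11-octahydrocyclodeca[b]furan-3-carbaldehyde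
Product: 20 [(4S,6R,10S)-6,10-dimethyl-7-oxo-4,10-bis(triethylsilyloxy)-4,5,6,7,8,9,10,11-octahydrocyclodeca[b]furan-3-yl]methyl acetate, via furylmethanol 19 (not isolated)
Conditions: NaBH4, MeOH–CH2Cl2, −78 °C; concentrate; then Ac2O, pyridine, DMAP (cat.), CH2Cl2, 0 °C
Reagents that add atoms: acetic anhydride, CC(=O)OC(C)=O
Why: At −78 °C borohydride reduces the aldehyde much faster than the hindered α-branched ring ketone, and acetylation of the primary alcohol installs the C13 acetate.

**Step 13**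
Reactants: 20 [(4S,6R,10S)-6,10-dimethyl-7-oxo-4,10-bis(triethylsilyloxy)-4,5,6,7,8,9,10,11-octahydrocyclodeca[b]furan-3-yl]methyl acetate
Product: 21 [(4S,6R,10S)-4-hydroxy-6,10-dimethyl-7-oxo-10-(triethylsilyloxy)-4,5,6,7,8,9,10,11-octahydrocyclodeca[b]furan-3-yl]methyl acetate
Conditions: AcOH–THF–H2O (3:1:1), 0 °C
Reagents that add atoms: none
Why: Selective acid desilylation removes the secondary C8 silyl ether well before the tertiary C4 one, and the conditions are too mild to ionise the 3-furyl carbinol.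

**Step 14**
Reactants: 22 (tert-butyldimethylsilyloxy)acetaldehyde; 23 2-(diethoxyphosphoryl)propanoic acid
Product: 24 (E)-4-(tert-butyldimethylsilyloxy)-2-methylbut-2-enoic acid
Conditions: 23, n-BuLi (2.05 equiv), THF, −78 °C; then 22, −78 °C to rt; 1 M HCl work-up
Reagents that add atoms: none
Why: The Horner–Wadsworth–Emmons reaction of the phosphonocarboxylate dianion gives the (E)-trisubstituted acid directly, with no ester hydrolysis step.

**Step 15**
Reactants: 21 [(4S,6R,10S)-4-hydroxy-6,10-dimethyl-7-oxo-10-(triethylsilyloxy)-4,5,6,7,8,9,10,11-octahydrocyclodeca[b]furan-3-yl]methyl acetate; 24 (E)-4-(tert-butyldimethylsilyloxy)-2-methylbut-2-enoic acid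
Product: 25 C8 (E)-4-(tert-butyldimethylsilyloxy)-2-methylbut-2-enoate of 21
Conditions: DCC, DMAP, CH2Cl2, 0 °C to rt
Reagents that add atoms: none
Why: Steglich esterification acylates the only free hydroxyl at oxygen, so C8 keeps its configuration.

**Step 16**
Reactants: 25 C8 (E)-4-(tert-butyldimethylsilyloxy)-2-methylbut-2-enoate of 21
Product: 28 bis-silylated seco target (C5=C6 ylidene butenolide, C1 ketone, C4 triethylsilyl ether), via furan endoperoxide 26 (not isolated), via hydroxybutenolide 27 (not isolated)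
Conditions: O2, methylene blue (cat.), iPr2NEt, CH2Cl2, visible light, −78 °C; then (CF3CO)2O, −78 to 0 °C
Reagents that add atoms: dioxygen, O=O
Why: Singlet oxygen adds to the furan in a [4+2] cycloaddition, the base removes the only bridgehead hydrogen (C12–H, Kornblum–DeLaMare opening) so C12 becomes the lactone carbonyl and C6 carries OH, and trifluoroacetylation of this sole hydroxyl followed by loss of a C5 hydrogen gives the alkene with C4 cis to C7, the less strained cis-cyclodecene geometry.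

**Step 17**
Reactants: 28 bis-silylated seco target
Product: 30 target CNP0154520.2, via seco hydroxy ketone 29 (not isolated)
Conditions: HF·pyridine, pyridine, THF, 0 °C to rt
Reagents that add atoms: none
Why: Buffered fluoride removes both silyl groups without ionising the allylic C4–O bond, and the C4 hydroxyl adds transannularly to the C1 ketone; only the face that puts C5 and C10 cis on the new oxolane can be spanned by the six-carbon bridge, so C4 (S) fixes C1 (R).

**Compound list**
1 | (S)-5-(hydroxymethyl)dihydrofuran-2(3H)-one | OC[C@@H]1CCC(=O)O1 | starting material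
2 | (S)-5-oxotetrahydrofuran-2-carbaldehyde | O=C[C@@H]1CCC(=O)O1 | intermediate
3 | (S)-5-ethynyldihydrofuran-2(3H)-one | C#C[C@@H]1CCC(=O)O1 | intermediate
4 | (3R,5S)-3-methyl-5-[(trimethylsilyl)ethynyl]dihydrofuran-2(3H)-one | O=C1[C@H](C)C[C@@H](C#C[Si](C)(C)C)O1 | intermediate
5 | (S)-(+)-linalool, (3S)-3,7-dimethylocta-1,6-dien-3-ol | C=C[C@@](C)(O)CCC=C(C)C | starting material
6 | (5S)-5-ethenyl-5-methyltetrahydrofuran-2-ol | C=C[C@]1(C)CCC(O)O1 | intermediate
7 | (3S)-5-iodo-3-methylpent-1-en-3-yl formate | C=C[C@@](C)(OC=O)CCI | intermediate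
8 | lithium (3S)-5-iodo-3-methylpent-1-en-3-olate | C=C[C@@](C)(O[Li])CCI | intermediate
9 | lithium (3S)-5-lithio-3-methylpent-1-en-3-olate | C=C[C@@](C)(O[Li])CC[Li] | intermediate
10 | (3S,7R,9S)-3,9-dihydroxy-3,7-dimethyl-11-(trimethylsilyl)undec-1-en-10-yn-6-one | C[Si](C)(C)C#C[C@@H](O)C[C@@H](C)C(=O)CC[C@](C)(O)C=C | intermediate
11 | (3S,7R,9S)-3,7-dimethyl-3,9-bis(triethylsilyloxy)-11-(trimethylsilyl)undec-1-en-10-yn-6-one | C[Si](C)(C)C#C[C@@H](O[Si](CC)(CC)CC)C[C@@H](C)C(=O)CC[C@](C)(O[Si](CC)(CC)CC)C=C | intermediate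
12 | (2S,6R,8S)-2,6-dimethyl-5-oxo-2,8-bis(triethylsilyloxy)-10-(trimethylsilyl)dec-9-ynal | C[Si](C)(C)C#C[C@@H](O[Si](CC)(CC)CC)C[C@@H](C)C(=O)CC[C@](C)(O[Si](CC)(CC)CC)C=O | intermediate
13 | (2S,6R,8S)-10-iodo-2,6-dimethyl-5-oxo-2,8-bis(triethylsilyloxy)dec-9-ynal | IC#C[C@@H](O[Si](CC)(CC)CC)C[C@@H](C)C(=O)CC[C@](C)(O[Si](CC)(CC)CC)C=O | intermediate
14 | (2R,4S,8S)-7-hydroxy-2,8-dimethyl-4,8-bis(triethylsilyloxy)cyclodec-5-yn-1-one, carbinol epimers | OC1C#C[C@@H](O[Si](CC)(CC)CC)C[C@@H](C)C(=O)CC[C@]1(C)O[Si](CC)(CC)CC | intermediate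
15 | propynal | C#CC=O | starting material
16 | (E)-3-oxoprop-1-enyl ether of 14 (propargyl vinyl ether) | O=C/C=C/OC1C#C[C@@H](O[Si](CC)(CC)CC)C[C@@H](C)C(=O)CC[C@]1(C)O[Si](CC)(CC)CC | intermediate
17 | 2-(cyclodeca-1,2-dienyl)malonaldehyde with allene C7=C6=C5, C1 ketone and C4, C8 silyl ethers | O=CC(C=O)C1=C=C[C@@](C)(O[Si](CC)(CC)CC)CCC(=O)[C@H](C)C[C@@H]1O[Si](CC)(CC)CC | intermediate
18 | (4S,6R,10S)-6,10-dimethyl-7-oxo-4,10-bis(triethylsilyloxy)-4,5,6,7,8,9,10,11-octahydrocyclodeca[b]furan-3-carbaldehyde | O=Cc1coc2C[C@@](C)(O[Si](CC)(CC)CC)CCC(=O)[C@H](C)C[C@H](O[Si](CC)(CC)CC)c12 | intermediate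
19 | (4S,6R,10S)-3-(hydroxymethyl)-6,10-dimethyl-4,10-bis(triethylsilyloxy)-5,6,8,9,10,11-hexahydrocyclodeca[b]furan-7(4H)-one | OCc1coc2C[C@@](C)(O[Si](CC)(CC)CC)CCC(=O)[C@H](C)C[C@H](O[Si](CC)(CC)CC)c12 | intermediate
20 | acetate of 19 | CC(=O)OCc1coc2C[C@@](C)(O[Si](CC)(CC)CC)CCC(=O)[C@H](C)C[C@H](O[Si](CC)(CC)CC)c12 | intermediate
21 | [(4S,6R,10S)-4-hydroxy-6,10-dimethyl-7-oxo-10-(triethylsilyloxy)-4,5,6,7,8,9,10,11-octahydrocyclodeca[b]furan-3-yl]methyl acetate | CC(=O)OCc1coc2C[C@@](C)(O[Si](CC)(CC)CC)CCC(=O)[C@H](C)C[C@H](O)c12 | intermediate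
22 | (tert-butyldimethylsilyloxy)acetaldehyde | O=CCO[Si](C)(C)C(C)(C)C | starting material
23 | 2-(diethoxyphosphoryl)propanoic acid | CCOP(=O)(OCC)C(C)C(=O)O | starting material
24 | (E)-4-(tert-butyldimethylsilyloxy)-2-methylbut-2-enoic acid | OC(=O)/C(C)=C/CO[Si](C)(C)C(C)(C)C | intermediate
25 | C8 (E)-4-(tert-butyldimethylsilyloxy)-2-methylbut-2-enoate of 21 | CC(=O)OCc1coc2C[C@@](C)(O[Si](CC)(CC)CC)CCC(=O)[C@H](C)C[C@H](OC(=O)/C(C)=C/CO[Si](C)(C)C(C)(C)C)c12 | intermediate
26 | C6,C12-endoperoxide of 25 (2,3,7-trioxabicyclo[2.2.1]heptene) | CC(=O)OCC1=C2[C@@H](OC(=O)/C(C)=C/CO[Si](C)(C)C(C)(C)C)C[C@@H](C)C(=O)CC[C@](C)(O[Si](CC)(CC)CC)CC24OOC1O4 | intermediate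
27 | C6-hydroxy butenolide (12,6-olide, C6 epimers) | CC(=O)OCC1=C2C(O)(C[C@@](C)(O[Si](CC)(CC)CC)CCC(=O)[C@H](C)C[C@@H]2OC(=O)/C(C)=C/CO[Si](C)(C)C(C)(C)C)OC1=O | intermediate
28 | bis-silylated seco target: 5E-ylidene butenolide, C1 ketone, C4 triethylsilyl ether, side-chain tert-butyldimethylsilyl ether | CC(=O)OCC1=C2/C(=C\[C@@](C)(O[Si](CC)(CC)CC)CCC(=O)[C@H](C)C[C@@H]2OC(=O)/C(C)=C/CO[Si](C)(C)C(C)(C)C)OC1=O | intermediate
29 | seco hydroxy ketone (open form of the target) | CC(=O)OCC1=C2/C(=C\[C@@](C)(O)CCC(=O)[C@H](C)C[C@@H]2OC(=O)/C(C)=C/CO)OC1=O | intermediate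
30 | (1R,4S,8S,10R)-13-acetoxy-1,4-epoxy-1-hydroxy-8-[(E)-4-hydroxy-2-methylbut-2-enoyloxy]germacra-5E,7(11)-dien-12,6-olide (CNP0154520.2) | CC(=O)OCC1=C2/C(=C\[C@]3(C)CC[C@@](O)(O3)[C@H](C)C[C@@H]2OC(=O)/C(C)=C/CO)OC1=O | target

**Count**
- Total steps: 17.
- Longest linear sequence: 14 (steps 1, 2, 5–13, 15–17). The branch through steps 3 and 4 is equally long.

**Steps most likely to fail**

**Step 9 (closure of the ten-membered cycloalkyne; strain and oligomerisation).**
The fallback sets out from 7 and 4 and comes back at 21. The two fragment unions are swapped so that no cycloalkyne is needed.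
- Ozonolysis of 7 gives (2S)-4-iodo-2-methyl-1-oxobutan-2-yl formate F1.
- N-iodosuccinimide/AgNO3 turns 4 into (3R,5S)-5-(iodoethynyl)-3-methyldihydrofuran-2(3H)-one F2.
- An intermolecular CrCl2/NiCl2 coupling joins them to the open-chain propargylic alcohol F3.
- 15 with DABCO gives its (E)-3-oxoprop-1-enyl ether F4.
- Ph3PAuCl/AgBF4 converts this to the open-chain furan-3-carbaldehyde F5. The lactone still masks C8–O and the formate masks C4–O.
- NaBH4 in MeOH, which also methanolyses the formate, followed by Ac2O/pyridine gives the hydroxy acetate F6.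
- Et3SiOTf/2,6-lutidine gives the triethylsilyl ether F7.
- SmI2 with catalytic NiI2 at high dilution then closes the ring at C1–C2. The alkylsamarium attacks the lactone carbonyl, which frees the C8 hydroxyl and gives 21.

**Step 4 (alkoxyl-radical fragmentation beside a vinyl group; lactone formation or addition of the hypoiodite to the alkene may compete).**
The fallback sets out from 6 and comes back at 10. C2 becomes nucleophilic as an enolate, and the surplus carbon leaves later.
- TEMPO/PhI(OAc)2 oxidises 6 to (5S)-5-ethenyl-5-methyldihydrofuran-2(3H)-one F8.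
- Its lithium enolate (LiN(iPr)2, two equivalents of F8) is C-acylated by lactone 4 in a crossed Claisen condensation to the 3-acyl lactone F9.
- Me3SnOH in 1,2-dichloroethane at 80 °C opens the tertiary lactone without touching the silylalkyne, and the β-keto acid decarboxylates to 10.

**Step 16 (photooxygenation and dehydration on the full substrate).**
The fallback sets out from 25 and comes back at 27. It is ionic rather than photochemical.
- N-bromosuccinimide in NaHCO3-buffered aqueous acetone opens the furan to the (Z)-keto enal F10.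
- NaClO2/NaH2PO4/2-methyl-2-butene oxidises the C12 aldehyde, and the keto acid closes to 27.
- 27 is dehydrated with (CF3CO)2O/iPr2NEt as in the main route.

**Further compounds**
F1 | step 9 | (2S)-4-iodo-2-methyl-1-oxobutan-2-yl formate | O=C[C@@](C)(OC=O)CCI
F2 | step 9 | (3R,5S)-5-(iodoethynyl)-3-methyldihydrofuran-2(3H)-one | O=C1[C@H](C)C[C@@H](C#CI)O1
F3 | step 9 | open-chain propargylic alcohol (C5 carbinol epimers; C4 formate, C2 iodide, C1/C8 lactone) | O=C1[C@H](C)C[C@@H](C#CC(O)[C@@](C)(OC=O)CCI)O1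
F4 | step 9 | (E)-3-oxoprop-1-enyl ether of F3 | O=C1[C@H](C)C[C@@H](C#CC(O/C=C/C=O)[C@@](C)(OC=O)CCI)O1
F5 | step 9 | open-chain furan-3-carbaldehyde (C4 formate, C2 iodide, C1/C8 lactone) | O=Cc1coc(C[C@@](C)(OC=O)CCI)c1[C@@H]2C[C@@H](C)C(=O)O2
F6 | step 9 | hydroxy acetate (C13 acetate, free C4 hydroxyl) | CC(=O)OCc1coc(C[C@@](C)(O)CCI)c1[C@@H]2C[C@@H](C)C(=O)O2
F7 | step 9 | triethylsilyl ether of F6 | CC(=O)OCc1coc(C[C@@](C)(O[Si](CC)(CC)CC)CCI)c1[C@@H]2C[C@@H](C)C(=O)O2
F8 | step 4 | (5S)-5-ethenyl-5-methyldihydrofuran-2(3H)-one | C=C[C@]1(C)CCC(=O)O1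
F9 | step 4 | (5S)-5-ethenyl-3-[(2R,4S)-4-hydroxy-2-methyl-6-(trimethylsilyl)hex-5-ynoyl]-5-methyldihydrofuran-2(3H)-one | C=C[C@]1(C)CC(C(=O)[C@H](C)C[C@H](O)C#C[Si](C)(C)C)C(=O)O1
F10 | step 16 | (Z)-keto enal from furan opening of 25 (C6 ketone, C12 aldehyde) | CC(=O)OC/C(C=O)=C1/C(=O)C[C@@](C)(O[Si](CC)(CC)CC)CCC(=O)[C@H](C)C[C@@H]1OC(=O)/C(C)=C/CO[Si](C)(C)C(C)(C)C
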